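**Plan**
- Retrosynthesis: the two inter-unit esters (C15–O of units A and B to the central carboxyl C6' of isocitrates B and C) are cut first, giving three copies of one monomer. In the monomer the C4–C5 and C9–C10 bonds (rings A and B) are cut back to an O-farnesyl (2R,3S)-isocitrate, then the allylic C11–O ether, then C3'–C4' of the isocitrate (malate + bromoacetate).
- Enabling feature: each drimane is a head-to-tail farnesyl chain. C4 (CH3 and equatorial C15H2–O) with its neighbour C3 maps onto a 2,3-epoxy alcohol, the C5=C10 and C9=C8 trisubstituted alkenes relay a C4 radical, C12 ends as the exocyclic methylene, and C11–O is the farnesyl C1–O, so the ether can be in place before the rings form.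
- Forward: (R)-malic acid → isocitrate triester → O-farnesylation → C15 hydroxylation → asymmetric epoxidation → bicyclisation (ring A, C1–C5/C10, then ring B) → removal of the temporary C3–OH → two esterifications → deprotection. The bicyclisation is the only ring-forming step; one batch of its product supplies the central unit and both outer units.
- Stereochemistry: C2' comes from (R)-malic acid and C3' from chelate-controlled anti alkylation. The temporary C3 centre comes from reagent-controlled epoxidation; C4, C5, C9 and C10 are relayed from it in the chair–chair cascade.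

Key step: step 8

Remark: drimane numbering is used (C11 = CH2O on C9, C12 = exocyclic methylene carbon, C15 = oxygenated 4α, equatorial carbon on C4); the isocitrate is numbered C1'OOMe–C2'H(O)–C3'H(C6'OO)–C4'H2–C5'OO; the units are A (free C6' acid), B (central) and C (free C15–OH). (R)-Malic acid, tert-butyl bromoacetate and (2E,6E)-farnesyl bromide are taken as commercial.

**Step 1**
Reactants: 1 (R)-malic acid
Product: 4 (3R)-3-hydroxy-4-methoxy-4-oxobutanoic acid, via trifluoroacetoxysuccinic anhydride 2 (not isolated), via trifluoroacetyl half-ester 3 (not isolated)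
Conditions: (CF3CO)2O, 0 °C → rt; evaporate; MeOH, rt
Reagents that add atoms: methanol, CO
Why: Regioselective anhydride alcoholysis: methanol opens the O-acylated cyclic anhydride at the more electrophilic carbonyl next to the acyloxy carbon and then removes the trifluoroacetate, so only C1' is esterified and the stereocentre is untouched.

**Step 2**
Reactants: 4 (3R)-3-hydroxy-4-methoxy-4-oxobutanoic acid
Product: 5 4-allyl 1-methyl (2R)-2-hydroxybutanedioate
Conditions: allyl bromide, KHCO3, DMF, rt
Reagents that add atoms: allyl bromide, C=CCBr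
Why: Carboxylate O-alkylation (SN2) under bicarbonate leaves the secondary hydroxyl and the α-stereocentre untouched.

**Step 3**
Reactants: 5 4-allyl 1-methyl (2R)-2-hydroxybutanedioate; 6 tert-butyl bromoacetate
Product: 7 (2R,3S)-isocitrate 1'-methyl 6'-allyl 5'-tert-butyl triester
Conditions: LiN(SiMe3)2 (2.2 equiv), THF, −78 → −20 °C; then 6, −78 → −40 °C; AcOH
Reagents that add atoms: none
Why: Fráter–Seebach alkylation: the chelated lithium alkoxide–enolate dianion is alkylated anti to the alkoxide oxygen, which sets C3' as S (threo-isocitrate), and the tert-butyl ester cannot lactonise onto the C2' hydroxyl.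

**Step 4**
Reactants: 7 (2R,3S)-isocitrate triester; 8 (2E,6E)-farnesyl bromide
Product: 9 O-[(2E,6E)-farnesyl] ether of 7
Conditions: Ag2O, 4 Å molecular sieves, CH2Cl2, dark, rt
Reagents that add atoms: none
Why: Ag2O-mediated Williamson-type O-alkylation with a primary allylic bromide runs without an alkoxide, so retro-aldol cleavage and β-elimination of the hydroxy triester are avoided and the 2E geometry is kept.

**Step 5**
Reactants: 9 farnesyl ether
Product: 10 (2E,6E,10E)-12-hydroxyfarnesyl ether
Conditions: SeO2 (cat.), t-BuOOH, salicylic acid (cat.), CH2Cl2, 0 °C → rt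
Reagents that add atoms: tert-butyl hydroperoxide, CC(C)(C)OO
Why: Riley allylic oxidation (ene reaction, then [2,3]-shift) picks the (E)-methyl of the terminal, most electron-rich trisubstituted alkene; the C2=C3 alkene is deactivated by the allylic oxygen and the allyl ester alkene is monosubstituted.

**Step 6**
Reactants: 10 12-hydroxyfarnesyl ether
Product: 11 (10S,11S)-10,11-epoxy-12-hydroxyfarnesyl ether
Conditions: Ti(OiPr)4 (cat.), L-(+)-diethyl tartrate, t-BuOOH, 4 Å molecular sieves, CH2Cl2, −20 °C
Reagents that add atoms: tert-butyl hydroperoxide, CC(C)(C)OO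
Why: Sharpless asymmetric epoxidation touches only the allylic alcohol, and the L-(+)-tartrate complex delivers oxygen to the face that gives the (10S,11S)-epoxide, whose C10 becomes the temporary (3S) centre of the drimane.

**Step 7**
Reactants: 11 epoxy alcohol
Product: 12 12-O-triethylsilyl epoxide
Conditions: Et3SiCl, imidazole, CH2Cl2, 0 °C
Reagents that add atoms: chlorotriethylsilane, CC[Si](Cl)(CC)CC
Why: Silylation of the primary alcohol masks C15–OH for the radical step and later tells it apart from C3–OH.

**Step 8**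
Reactants: 12 12-O-triethylsilyl epoxide
Product: 13 3β-hydroxy-15-(triethylsilyloxy)drim-8(12)-en-11-yl isocitrate ether (4α-CH2OSiEt3, 4β-CH3, 5α-H, 9β-CH2O, 10β-CH3)
Conditions: Cp2TiCl2 (2.5 equiv), Mn powder, THF, rt (gives Cp2TiCl, trivalent titanium); slow addition of 12; then aq. NaH2PO4
Reagents that add atoms: none
Why: Cp2TiCl transfers one electron to the epoxide and cleaves the C4–O bond homolytically, giving a tertiary C4 radical that keeps the C3–O–Ti stereocentre; this radical adds 6-endo-trig to the C5=C10 alkene (ring A) and the new tertiary C10 radical adds 6-endo-trig to the C9=C8 alkene (ring B) through an all-chair, trans-anti fold. The closest known reaction type is the titanocene-mediated reductive opening and radical cyclisation of 2,3-epoxypolyprenes, which turns epoxyfarnesyl esters into 3β-hydroxy drim-8(12)-enes. C5, C10 and C9 follow from the E,E geometry of the two trisubstituted alkenes in the chair–chair fold (trans ring fusion, equatorial 9β-CH2O), and the absolute sense follows from the (3S) C–O–Ti centre, which sits equatorial. At the planar C4 radical the larger CH2OSiEt3 group should take the equatorial (α) position and the methyl the axial one, the same outcome that a concerted opening of the (E)-epoxide would give. The step needs 6-endo over 5-exo closure, secured because attack at the less substituted alkene terminus gives tertiary radicals, and exocyclic termination, secured because the tertiary C8 radical is trapped by a second Cp2TiCl and the alkyltitanium loses a β-hydride from the C12 methyl. The esters, the silyl ether and the allylic ether are inert to Cp2TiCl, so the isocitrate stays intact.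

**Step 9**
Reactants: 13 3β-hydroxy bicyclic monomer
Product: 14 3-O-(imidazol-1-ylthiocarbonyl) derivative of 13
Conditions: 1,1'-thiocarbonyldiimidazole, DMAP (cat.), ClCH2CH2Cl, 70 °C
Reagents that add atoms: 1,1'-thiocarbonyldiimidazole, S=C(n1ccnc1)n1ccnc1
Why: Acyl transfer to the only free hydroxyl (equatorial C3–OH) installs the thiocarbonyl group for the first half of a Barton–McCombie deoxygenation.

**Step 10**
Reactants: 14 thiocarbonyl derivative
Product: 15 3-deoxy monomer (15-O-SiEt3; 6'-allyl, 5'-tert-butyl, 1'-methyl esters)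
Conditions: Bu3SnH, AIBN (cat.), toluene, 100 °C
Reagents that add atoms: none
Why: Barton–McCombie deoxygenation: the stannyl radical adds to C=S, β-scission gives the secondary C3 radical and Bu3SnH reduces it; no stereocentre is involved and the remote alkenes cannot be reached.

**Step 11**
Reactants: 15 3-deoxy monomer
Product: 16 monomer acid (C6' carboxylic acid free)
Conditions: Pd(PPh3)4 (cat., zerovalent palladium), morpholine, THF, rt
Reagents that add atoms: none
Why: Tsuji–Trost deallylation ionises only the allyl ester and morpholine traps the π-allyl, so the methyl and tert-butyl esters, the silyl ether and the exocyclic alkene stay intact.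

**Step 12**
Reactants: 15 3-deoxy monomer
Product: 18 hydroxy acid (C15–OH and C5' acid free; 6'-allyl ester), via trimethylsilyl ester 17 (not isolated)
Conditions: Me3SiOTf, 2,6-lutidine, CH2Cl2, 0 °C; then 0.5 M aq. HCl–THF, rt
Reagents that add atoms: none
Why: Silyl triflate-mediated tert-butyl ester cleavage (O-silylation, loss of isobutene) under lutidine buffer spares the acid-sensitive exocyclic alkene, and the dilute-acid work-up hydrolyses the silyl ester and the primary triethylsilyl ether.

**Step 13**
Reactants: 18 hydroxy acid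
Product: 19 unit A alcohol (C15–OH; 5'-methyl, 6'-allyl, 1'-methyl esters)
Conditions: Me3SiCHN2, MeOH–toluene, 0 °C
Reagents that add atoms: (trimethylsilyl)diazomethane, C[Si](C)(C)C=[N+]=[N-]
Why: Diazoalkane esterification methylates only the carboxylic acid, which gives the C5' methyl ester of unit A and leaves the alcohol free.

**Step 14**
Reactants: 16 monomer acid; 19 unit A alcohol
Product: 21 dimer A–B (unit B 15-O-SiEt3), via trichlorobenzoyl mixed anhydride 20 (not isolated)
Conditions: 2,4,6-trichlorobenzoyl chloride, Et3N, toluene, rt; then 19, DMAP, toluene, rt → 40 °C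
Reagents that add atoms: none
Why: Yamaguchi esterification: DMAP attacks the mixed anhydride at the isocitrate carbonyl (the aroyl carbonyl is shielded by two ortho chlorines) and the acyl-pyridinium acylates the neopentyl primary C15–OH; no stereocentre is formed.

**Step 15**
Reactants: 21 dimer A–B silyl ether
Product: 22 dimer A–B alcohol (unit B C15–OH)
Conditions: pyridinium p-toluenesulfonate, MeOH–CH2Cl2, rt
Reagents that add atoms: none
Why: Mild acid-catalysed methanolysis removes only the primary triethylsilyl ether; tert-butyl, allyl and methyl esters and the alkenes are stable.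

**Step 16**
Reactants: 22 dimer A–B alcohol; 16 monomer acid
Product: 24 protected trimer A–B–C, via 2-methyl-6-nitrobenzoyl mixed anhydride 23 (not isolated)
Conditions: 16, 22, 2-methyl-6-nitrobenzoic anhydride, Et3N, DMAP, CH2Cl2, rt
Reagents that add atoms: none
Why: Shiina esterification: the carboxylate of 16 opens 2-methyl-6-nitrobenzoic anhydride to the mixed anhydride, DMAP attacks its isocitrate carbonyl (the aroyl carbonyl is flanked by the ortho methyl and nitro groups) and the acyl-pyridinium acylates the neopentyl C15–OH of unit B; because the acid is activated in the presence of the alcohol, the valuable dimer can be used in near-equimolar amount and the activated acid is short-lived; no stereocentre is formed.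

**Step 17**
Reactants: 24 protected trimer
Product: 26 trimer with both C5' acids and C15–OH free (6'-allyl ester on unit A), via bis(trimethylsilyl) ester 25 (not isolated)
Conditions: Me3SiOTf, 2,6-lutidine, CH2Cl2, 0 °C; then 0.5 M aq. HCl–THF, rt
Reagents that add atoms: none
Why: The same buffered silyl triflate cleavage removes both tert-butyl esters, and the dilute-acid work-up frees the acids and the C15 alcohol while the methyl, allyl and neopentyl esters and the three exocyclic alkenes should survive.

**Step 18**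
Reactants: 26 trimer mono-allyl ester
Product: 27 target
Conditions: Pd(PPh3)4 (cat., zerovalent palladium), morpholine, THF, rt; aq. citric acid work-up
Reagents that add atoms: none
Why: Tsuji–Trost deallylation frees the last carboxylic acid (C6' of unit A) under neutral conditions that touch no other group.

**Compound list**
1 | (R)-malic acid | O[C@H](CC(=O)O)C(=O)O | starting material
2 | (R)-2-(trifluoroacetoxy)succinic anhydride | O=C1C[C@@H](OC(=O)C(F)(F)F)C(=O)O1 | intermediate
3 | (3R)-4-methoxy-4-oxo-3-(trifluoroacetoxy)butanoic acid | COC(=O)[C@H](OC(=O)C(F)(F)F)CC(=O)O | intermediate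
4 | (3R)-3-hydroxy-4-methoxy-4-oxobutanoic acid | COC(=O)[C@H](O)CC(=O)O | intermediate
5 | 4-allyl 1-methyl (2R)-2-hydroxybutanedioate | COC(=O)[C@H](O)CC(=O)OCC=C | intermediate
6 | tert-butyl bromoacetate | CC(C)(C)OC(=O)CBr | starting material
7 | 2-allyl 3-tert-butyl 1-methyl (1R,2S)-1-hydroxypropane-1,2,3-tricarboxylate | O[C@@H](C(=O)OC)[C@H](CC(=O)OC(C)(C)C)C(=O)OCC=C | intermediate
8 | (2E,6E)-farnesyl bromide | CC(C)=CCC/C(C)=C/CC/C(C)=C/CBr | starting material
9 | O-[(2E,6E)-farnesyl] ether of 7 | CC(C)=CCC/C(C)=C/CC/C(C)=C/CO[C@@H](C(=O)OC)[C@H](CC(=O)OC(C)(C)C)C(=O)OCC=C | intermediate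
10 | (2E,6E,10E)-12-hydroxyfarnesyl ether | OC/C(C)=C/CC/C(C)=C/CC/C(C)=C/CO[C@@H](C(=O)OC)[C@H](CC(=O)OC(C)(C)C)C(=O)OCC=C | intermediate
11 | (10S,11S)-10,11-epoxy-12-hydroxyfarnesyl ether | OC[C@]1(C)O[C@H]1CC/C(C)=C/CC/C(C)=C/CO[C@@H](C(=O)OC)[C@H](CC(=O)OC(C)(C)C)C(=O)OCC=C | intermediate
12 | 12-O-triethylsilyl ether of 11 | CC[Si](CC)(CC)OC[C@]1(C)O[C@H]1CC/C(C)=C/CC/C(C)=C/CO[C@@H](C(=O)OC)[C@H](CC(=O)OC(C)(C)C)C(=O)OCC=C | intermediate
13 | 3β-hydroxy-15-(triethylsilyloxy)drim-8(12)-en-11-yl ether of the isocitrate triester | C=C1CC[C@H]2[C@](C)(CO[Si](CC)(CC)CC)[C@@H](O)CC[C@]2(C)[C@H]1CO[C@@H](C(=O)OC)[C@H](CC(=O)OC(C)(C)C)C(=O)OCC=C | intermediate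
14 | 3-O-(imidazol-1-ylthiocarbonyl) derivative of 13 | C=C1CC[C@H]2[C@](C)(CO[Si](CC)(CC)CC)[C@@H](OC(=S)n3ccnc3)CC[C@]2(C)[C@H]1CO[C@@H](C(=O)OC)[C@H](CC(=O)OC(C)(C)C)C(=O)OCC=C | intermediate
15 | 3-deoxy monomer (15-O-SiEt3; 6'-allyl, 5'-tert-butyl, 1'-methyl) | C=C1CC[C@H]2[C@](C)(CO[Si](CC)(CC)CC)CCC[C@]2(C)[C@H]1CO[C@@H](C(=O)OC)[C@H](CC(=O)OC(C)(C)C)C(=O)OCC=C | intermediate
16 | monomer acid (C6' acid free) | C=C1CC[C@H]2[C@](C)(CO[Si](CC)(CC)CC)CCC[C@]2(C)[C@H]1CO[C@@H](C(=O)OC)[C@H](CC(=O)OC(C)(C)C)C(=O)O | intermediate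
17 | C5' trimethylsilyl ester of the monomer | C=C1CC[C@H]2[C@](C)(CO[Si](CC)(CC)CC)CCC[C@]2(C)[C@H]1CO[C@@H](C(=O)OC)[C@H](CC(=O)O[Si](C)(C)C)C(=O)OCC=C | intermediate
18 | hydroxy acid (C15–OH, C5' acid; 6'-allyl) | C=C1CC[C@H]2[C@](C)(CO)CCC[C@]2(C)[C@H]1CO[C@@H](C(=O)OC)[C@H](CC(=O)O)C(=O)OCC=C | intermediate
19 | unit A alcohol (C15–OH; 5'-methyl, 6'-allyl) | C=C1CC[C@H]2[C@](C)(CO)CCC[C@]2(C)[C@H]1CO[C@@H](C(=O)OC)[C@H](CC(=O)OC)C(=O)OCC=C | intermediate
20 | mixed anhydride of 16 with 2,4,6-trichlorobenzoic acid | C=C1CC[C@H]2[C@](C)(CO[Si](CC)(CC)CC)CCC[C@]2(C)[C@H]1CO[C@@H](C(=O)OC)[C@H](CC(=O)OC(C)(C)C)C(=O)OC(=O)c3c(Cl)cc(Cl)cc3Cl | intermediate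
21 | dimer A–B, unit B 15-O-SiEt3 | C=C1CC[C@H]2[C@](C)(COC(=O)[C@@H](CC(=O)OC(C)(C)C)[C@@H](OC[C@H]3C(=C)CC[C@H]4[C@](C)(CO[Si](CC)(CC)CC)CCC[C@]34C)C(=O)OC)CCC[C@]2(C)[C@H]1CO[C@@H](C(=O)OC)[C@H](CC(=O)OC)C(=O)OCC=C | intermediate
22 | dimer A–B, unit B C15–OH | C=C1CC[C@H]2[C@](C)(COC(=O)[C@@H](CC(=O)OC(C)(C)C)[C@@H](OC[C@H]3C(=C)CC[C@H]4[C@](C)(CO)CCC[C@]34C)C(=O)OC)CCC[C@]2(C)[C@H]1CO[C@@H](C(=O)OC)[C@H](CC(=O)OC)C(=O)OCC=C | intermediate
23 | mixed anhydride of 16 with 2-methyl-6-nitrobenzoic acid | C=C1CC[C@H]2[C@](C)(CO[Si](CC)(CC)CC)CCC[C@]2(C)[C@H]1CO[C@@H](C(=O)OC)[C@H](CC(=O)OC(C)(C)C)C(=O)OC(=O)c3c(C)cccc3[N+](=O)[O-] | intermediate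
24 | protected trimer A–B–C | C=C1CC[C@H]2[C@](C)(COC(=O)[C@@H](CC(=O)OC(C)(C)C)[C@@H](OC[C@H]3C(=C)CC[C@H]4[C@](C)(COC(=O)[C@@H](CC(=O)OC(C)(C)C)[C@@H](OC[C@H]5C(=C)CC[C@H]6[C@](C)(CO[Si](CC)(CC)CC)CCC[C@]56C)C(=O)OC)CCC[C@]34C)C(=O)OC)CCC[C@]2(C)[C@H]1CO[C@@H](C(=O)OC)[C@H](CC(=O)OC)C(=O)OCC=C | intermediate
25 | bis(trimethylsilyl) ester of the trimer | C=C1CC[C@H]2[C@](C)(COC(=O)[C@@H](CC(=O)O[Si](C)(C)C)[C@@H](OC[C@H]3C(=C)CC[C@H]4[C@](C)(COC(=O)[C@@H](CC(=O)O[Si](C)(C)C)[C@@H](OC[C@H]5C(=C)CC[C@H]6[C@](C)(CO[Si](CC)(CC)CC)CCC[C@]56C)C(=O)OC)CCC[C@]34C)C(=O)OC)CCC[C@]2(C)[C@H]1CO[C@@H](C(=O)OC)[C@H](CC(=O)OC)C(=O)OCC=C | intermediate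
26 | trimer diacid, C15–OH free, 6'-allyl ester on unit A | C=C1CC[C@H]2[C@](C)(COC(=O)[C@@H](CC(=O)O)[C@@H](OC[C@H]3C(=C)CC[C@H]4[C@](C)(COC(=O)[C@@H](CC(=O)O)[C@@H](OC[C@H]5C(=C)CC[C@H]6[C@](C)(CO)CCC[C@]56C)C(=O)OC)CCC[C@]34C)C(=O)OC)CCC[C@]2(C)[C@H]1CO[C@@H](C(=O)OC)[C@H](CC(=O)OC)C(=O)OCC=C | intermediate
27 | target | C=C1CC[C@H]2[C@](C)(COC(=O)[C@@H](CC(=O)O)[C@@H](OC[C@H]3C(=C)CC[C@H]4[C@](C)(COC(=O)[C@@H](CC(=O)O)[C@@H](OC[C@H]5C(=C)CC[C@H]6[C@](C)(CO)CCC[C@]56C)C(=O)OC)CCC[C@]34C)C(=O)OC)CCC[C@]2(C)[C@H]1CO[C@@H](C(=O)OC)[C@H](CC(=O)OC)C(=O)O | target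

**Totals**
Total step count: 18. Longest linear sequence: 17 steps (steps 1–10 and 12–18; step 11 is the branch that supplies acid 16).

**Steps most likely to fail**

Step 4. What may go wrong: silver-assisted ionisation of the allylic bromide runs ahead of O-alkylation of the hindered C2' hydroxyl, so that allylic transposition to the tertiary ether and E/Z scrambling take over. Fallback (π-allyl route instead of halide abstraction): it sets out from 7. Commercial (2E,6E)-farnesol is converted with methyl chloroformate and pyridine into (2E,6E)-farnesyl methyl carbonate F1. The zinc alkoxide of 7 (Et2Zn, THF) is then allylated by F1 with Pd(OAc)2 and 2-(di-tert-butylphosphino)biphenyl (Tsuji–Trost O-allylation through a π-allyl complex of zerovalent palladium, attack at the unsubstituted terminus). This gives 9, where the route is rejoined.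

Step 8. What may go wrong: the C8 radical abstracts the captodative C2'–H by 1,5-hydrogen transfer instead of being trapped by titanium, the titanium-bound C4 radical is reduced before ring A closes, or face control at the planar C4 radical is lost. Fallback (polar instead of radical cascade): it sets out from 12 and comes back at 13, with no new compound on the way (F0). MeAlCl2 in CH2Cl2 at −78 °C opens the epoxide in an SN2-like attack of the C5=C10 alkene, so that C4 is fixed by inversion from the (E)-epoxide geometry; ring B closes by cation–olefin addition and the C8 cation loses a C12 proton. The exocyclic isomer 13 is then separated from its Δ7 isomer on AgNO3-impregnated silica gel.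

Step 14 (the esterification of step 16 carries the same risk at the second ester bond). What may go wrong: acyl transfer to the neopentyl C15 hydroxyl is slow, so that the acyl-pyridinium species epimerises at C3' or loses the C2' alkoxide by β-elimination before it is captured. Fallback (alkylative esterification, in which the acid is never activated): it sets out from 19. Tf2O and 2,6-lutidine in CH2Cl2 at −78 °C give the C15 trifluoromethanesulfonate of 19 F2. SN2 displacement of this primary triflate by the cesium carboxylate of 16 (Cs2CO3, 18-crown-6, DMF, rt to 40 °C) gives 21, where the route is rejoined.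

**Further compounds**
F1 | step 4 | (2E,6E)-farnesyl methyl carbonate | CC(C)=CCC/C(C)=C/CC/C(C)=C/COC(=O)OC
F0 | step 8 | none | none
F2 | step 14 | C15 trifluoromethanesulfonate of 19 | C=C1CC[C@H]2[C@](C)(COS(=O)(=O)C(F)(F)F)CCC[C@]2(C)[C@H]1CO[C@@H](C(=O)OC)[C@H](CC(=O)OC)C(=O)OCC=C
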